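Start from the catalyst.

| setting | maple | larch | flask |
|---|---|---|---|
| left-handed substrate | 0.10 M | 0.10 M | 0.10 M |
| right-handed substrate | 0.10 M | 0.10 M | 0.10 M |
| coupling partner | 0.12 M | 0.12 M | 0.120 M |
| free catalyst | 5 mM | 2.5 mM | 5.0 mM |
| impurity | 1 mM | 1 mM | 1.0 mM |
| remark | the very flask that is asked about, followed so far | run made earlier |  |

| run | time / h | left-handed product / % |
|---|---|---|
| maple | 1.00 | 2.6 |
| maple | 2.00 | 4.4 |
| maple | 3.00 | 6.4 |
| maple | 4.00 | 8.8 |
| maple | 5.00 | 8.2 |
| maple | 6.00 | 9.5 |
| larch | 1.00 | 1.3 |
| larch | 2.00 | 2.5 |
| larch | 3.00 | 2.4 |
| larch | 5.00 | 3.8 |
| larch | 8.00 | 6.5 |
| larch | 15.0 | 9.2 |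

(each reading ± 0.5 percentage points)

- apparent order in coupling partner when 20% of the left-handed substrate and right-handed substrate together are converted (percent change of the rate of making left-handed product for one percent more coupling partner charged)
- apparent order in free catalyst when 20% of the left-handed substrate and right-handed substrate together are converted (percent change of the rate of making left-handed product for one percent more free catalyst charged)

- free catalyst is single-handed; left-handed substrate and right-handed substrate are mirror images of each other, charged as a racemate, each of them at the stated concentration
- no earlier run changes the charge of coupling partner; that part of a forecast is a guess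

Build the flask up in steps, as my own reckoning. With the main step alone, the rate goes as left-handed substrate times coupling partner times free catalyst. Reading at a fixed conversion means a fixed 0.0400 M of partner is gone, so one percent more charge is 1.50 percent more partner left, and the catalyst order is one.

Now let impurity take catalyst one for one, leaving a working charge W of 4.00 mM in the flask. The catalyst order becomes 1.25, and larch agrees roughly: by the readings it needs 2.50 times maple's time for similar product, against 2.67 from W.

Then comes the fade, a loss of free catalyst as the run goes on. Let g be clean conversion, meaning conversion with depletion divided out and all of it counted as left-handed product. Maple gives 0.00957 M and 0.0230 M at 2.00 h and 6.00 h; larch gives 0.00817 M and 0.0221 M at 5.00 h and 15.0 h. The mark, the moment when 20% of both substrates together is converted, needs 0.0632 M.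

If catalyst dies in pairs, the clean rate falls exponentially with g, at the same pace for any W. Comparing each run's early and late clean rates and extending to the mark gives 1.94 for maple and 0.896 for larch, a wide spread, read from readings with a scatter of 0.5 percentage points. Their mean is the fade L, the natural log of working catalyst over free catalyst at the mark: 1.42.

In this reckoning more partner charged reaches the mark at a smaller g, so with less fade, and the partner order is the depletion term 1.50 plus L times the sensitivity of g, taken as the mean of one at the start and 1.50 at the mark: 3.28. The catalyst order stays 1.25.

The forecast gives 1.2 for the partner order and 1.25 for the catalyst order, saying of the partner “Saturation would lower it”.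

The flask gives 3.0 for the partner order and 1.3 for the catalyst order.

    coupling partner + free catalyst + left-handed substrate → free catalyst + left-handed product (k = 1.80 M⁻² min⁻¹)
    free catalyst + impurity → spent catalyst A (k = 250 M⁻¹ min⁻¹)
    2 free catalyst → spent catalyst B (k = 0.250 M⁻¹ min⁻¹)
    coupling partner + free catalyst + right-handed substrate → free catalyst + right-handed product (k = 0.250 M⁻² min⁻¹)

By 2.00 h impurity stood at 0%, with spent catalyst A at 20.0% of the catalyst charged, while the left-handed step had 25% of its turnover up to 20.0 h behind it. At 20.0 h, close to the 19.3 h of the mark, free catalyst was 23.5% and spent catalyst B 56.5%, so L reckoned at that time is 1.22, and the partner order reckoned from it 3.02. Right-handed product then stood at 2.88%.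

All runs are calculated with constants of no real substance.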